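**Plan**

- Retrosynthesis: the aryl ether bond O–C2' of the oxocine is cut first (tertiary alkoxide plus 2'-fluoride). Then come C11–OH (Markovnikov hydration of a C3 prenyl group), ring C at O1–C2 and C2–C3 (cyclodehydration, Baker–Venkataraman acyl transfer) and C9–C10 (prenylation of an acetophenone methyl group).
- Enabling feature: C2' of ring B is ortho to C1', and C1' is conjugated through C2=C3 of ring C with the C4 carbonyl. A 2'-fluoride on the flavone is therefore the fluoride of a vinylogous ortho-fluoroaryl ketone, and the bridge C3–C9H2–C10H2–C11Me2–O can be closed onto C2' by SNAr.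
- Forward order: ring A is bought; the C9–C11 chain is joined to the ketone; ring B arrives as an ester and ring C is closed; the alkene is hydrated; the eight-membered oxocine is closed; hydrogenolysis frees both phenols.
- The 4'-oxygen is carried from the start as a benzyl ether, so ring B holds a single fluoride and no substitution on the finished, base-sensitive chromone is needed afterwards.
- Stereochemistry: the target has no stereocentre, so nothing has to be set.

Key step: step 6

Remark: the twisted oxocine is taken as conformationally mobile (no stable axis), and 4-(benzyloxy)-2-fluorobenzoic acid is taken as a purchasable building block.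

**Route**

Step 1
Reactants: 1 2',6'-dihydroxy-4'-methoxyacetophenone
Product: 2 1-(2-benzyloxy-6-hydroxy-4-methoxyphenyl)ethanone
Conditions: BnBr (1.0 equiv), K2CO3, acetone, reflux
Reagents that add atoms: benzyl bromide, BrCc1ccccc1
Why: Williamson etherification in which, with one equivalent of halide, the first phenol is alkylated and the remaining one, locked in a hydrogen bond to the ketone, is much less nucleophilic, so the mono-ether should form selectively.

Step 2
Reactants: 2 1-(2-benzyloxy-6-hydroxy-4-methoxyphenyl)ethanone; 3 prenyl bromide (1-bromo-3-methylbut-2-ene)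
Product: 5 1-(2-benzyloxy-6-hydroxy-4-methoxyphenyl)-5-methylhex-4-en-1-one, via dilithium dianion 4 (not isolated)
Conditions: LiN(i-Pr)2 (2.2 equiv), THF, −78 °C; then 3 (1.0 equiv), −78 to −20 °C
Reagents that add atoms: prenyl bromide (compound 3), CC(C)=CCBr
Why: Enolate alkylation of a phenoxide–enolate dianion, in which the lithium phenoxide is inert to the allylic bromide in cold THF while the more basic methyl-ketone enolate is C-alkylated by SN2, and one equivalent of halide should hold back a second alkylation.

Step 3
Reactants: 5 1-(2-benzyloxy-6-hydroxy-4-methoxyphenyl)-5-methylhex-4-en-1-one; 6 4-(benzyloxy)-2-fluorobenzoic acid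
Product: 7 3-benzyloxy-5-methoxy-2-(5-methylhex-4-enoyl)phenyl 4-benzyloxy-2-fluorobenzoate
Conditions: DCC, DMAP (cat.), CH2Cl2, 0 °C to rt
Reagents that add atoms: 4-(benzyloxy)-2-fluorobenzoic acid (compound 6), OC(=O)c1ccc(OCc2ccccc2)cc1F
Why: Steglich esterification, in which DMAP turns the O-acylisourea into an acylpyridinium ion reactive enough to acylate the hydrogen-bonded phenol.

Step 4
Reactants: 7 3-benzyloxy-5-methoxy-2-(5-methylhex-4-enoyl)phenyl 4-benzyloxy-2-fluorobenzoate
Product: 9 5-benzyloxy-2-(4-benzyloxy-2-fluorophenyl)-7-methoxy-3-(3-methylbut-2-enyl)chromen-4-one, via 1,3-diketone 8 (not isolated)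
Conditions: LiN(SiMe3)2 (2.5 equiv), THF, −78 to 0 °C; AcOH quench, concentrate; NaOAc, AcOH, 100 °C
Reagents that add atoms: none
Why: Baker–Venkataraman rearrangement followed by cyclodehydration, in which the ketone enolate takes the neighbouring aroyl group through a six-membered transition state, and in buffered hot acetic acid the phenol adds to the aryl ketone and the hemiketal loses water (helped by the para-benzyloxy group), a medium too weakly acidic to protonate the trisubstituted alkene and not basic enough to let the enol oxygen displace the fluoride.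

Step 5
Reactants: 9 5-benzyloxy-2-(4-benzyloxy-2-fluorophenyl)-7-methoxy-3-(3-methylbut-2-enyl)chromen-4-one
Product: 10 5-benzyloxy-2-(4-benzyloxy-2-fluorophenyl)-3-(3-hydroxy-3-methylbutyl)-7-methoxychromen-4-one
Conditions: Co(acac)2 (cat.), PhSiH3, O2 (1 atm), i-PrOH/THF, rt
Reagents that add atoms: dioxygen, O=O
Why: Mukaiyama hydration, in which a cobalt hydride formed from the silane passes a hydrogen atom to the electron-rich trisubstituted alkene, the tertiary radical is trapped by O2 and reduced to the Markovnikov alcohol, and the tetrasubstituted, electron-poor C2=C3 bond of the chromone should stay untouched.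

Step 6
Reactants: 10 5-benzyloxy-2-(4-benzyloxy-2-fluorophenyl)-3-(3-hydroxy-3-methylbutyl)-7-methoxychromen-4-one
Product: 12 5,4'-di-O-benzylcyclointegrin, via potassium alkoxide 11 (not isolated)
Conditions: KN(SiMe3)2 (1.1 equiv), 18-crown-6 (1.1 equiv), THF (0.01 M), 0 °C, then 65 °C
Reagents that add atoms: none
Why: Deprotonation gives the potassium tertiary alkoxide, which adds to C2' to form a Meisenheimer anion whose charge passes through C1' and C2=C3 onto the C4 oxygen, and loss of fluoride then restores ring B (addition–elimination SNAr). The closest known reaction type is the intramolecular etherification of ortho-fluoroaryl ketones and their vinylogues by tethered alkoxides, here stretched to a tertiary alkoxide and an eight-membered ring. The oxocine closes through an eight-membered transition state at an sp2 carbon (endo with respect to the C1'–C2' bond that relays the charge), helped by the gem-dimethyl group, by four contiguous sp2 ring atoms and by the twist about C2–C1' that holds the 2'-fluoride over the C3 chain. No stereocentre is formed. The step needs substitution at C2' to win over six-membered oxa-Michael addition at C2 and the opening of ring C that can follow it; both are reversible and return the alkoxide whereas loss of KF is not, and with the 4'-oxygen already in place ring B offers no second leaving group. That benzyl ether is meta to C2', so its lone pair does not reach C1', C3' or C5' where the charge sits, and the 5-oxygen is kept as a benzyl ether because a 5-phenoxide would switch off the carbonyl as acceptor.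

Step 7
Reactants: 12 5,4'-di-O-benzylcyclointegrin
Product: 13 cyclointegrin
Conditions: H2 (1 atm), 10% Pd/C, EtOAc/MeOH, rt
Reagents that add atoms: none
Why: Hydrogenolysis of the two benzyl aryl ethers over palladium, under which the tetrasubstituted chromone double bond and the non-benzylic tertiary alkyl aryl ether should not be reduced.

**Compound list**

1 | 2',6'-dihydroxy-4'-methoxyacetophenone | COc1cc(O)c(C(C)=O)c(O)c1 | starting material
2 | 1-(2-benzyloxy-6-hydroxy-4-methoxyphenyl)ethanone | COc1cc(O)c(C(C)=O)c(OCc2ccccc2)c1 | intermediate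
3 | prenyl bromide (1-bromo-3-methylbut-2-ene) | CC(C)=CCBr | starting material
4 | dilithium phenoxide–enolate of 2 | [Li+].[Li+].COc1cc([O-])c(C([O-])=C)c(OCc2ccccc2)c1 | intermediate
5 | 1-(2-benzyloxy-6-hydroxy-4-methoxyphenyl)-5-methylhex-4-en-1-one | COc1cc(O)c(C(=O)CCC=C(C)C)c(OCc2ccccc2)c1 | intermediate
6 | 4-(benzyloxy)-2-fluorobenzoic acid | OC(=O)c1ccc(OCc2ccccc2)cc1F | starting material
7 | 3-benzyloxy-5-methoxy-2-(5-methylhex-4-enoyl)phenyl 4-benzyloxy-2-fluorobenzoate | COc1cc(OC(=O)c2ccc(OCc3ccccc3)cc2F)c(C(=O)CCC=C(C)C)c(OCc2ccccc2)c1 | intermediate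
8 | 1-(2-benzyloxy-6-hydroxy-4-methoxyphenyl)-3-(4-benzyloxy-2-fluorophenyl)-2-(3-methylbut-2-enyl)propane-1,3-dione (racemic, enolisable) | COc1cc(O)c(C(=O)C(CC=C(C)C)C(=O)c2ccc(OCc3ccccc3)cc2F)c(OCc2ccccc2)c1 | intermediate
9 | 5-benzyloxy-2-(4-benzyloxy-2-fluorophenyl)-7-methoxy-3-(3-methylbut-2-enyl)chromen-4-one | COc1cc(OCc2ccccc2)c2c(=O)c(CC=C(C)C)c(-c3ccc(OCc4ccccc4)cc3F)oc2c1 | intermediate
10 | 5-benzyloxy-2-(4-benzyloxy-2-fluorophenyl)-3-(3-hydroxy-3-methylbutyl)-7-methoxychromen-4-one | COc1cc(OCc2ccccc2)c2c(=O)c(CCC(C)(C)O)c(-c3ccc(OCc4ccccc4)cc3F)oc2c1 | intermediate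
11 | potassium tertiary alkoxide of 10 | [K+].COc1cc(OCc2ccccc2)c2c(=O)c(CCC(C)(C)[O-])c(-c3ccc(OCc4ccccc4)cc3F)oc2c1 | intermediate
12 | 5,4'-di-O-benzylcyclointegrin (5-benzyloxy-7-methoxyflavone with the bridge C3–CH2CH2C(CH3)2–O–C2' and a 4'-benzyloxy group) | COc1cc(OCc2ccccc2)c2c(=O)c3c(oc2c1)-c1ccc(OCc2ccccc2)cc1OC(C)(C)CC3 | intermediate
13 | cyclointegrin (5-hydroxy-7-methoxyflavone with the bridge C3–CH2CH2C(CH3)2–O–C2' and a 4'-hydroxy group) | COc1cc(O)c2c(=O)c3c(oc2c1)-c1ccc(O)cc1OC(C)(C)CC3 | target

**Step count**

Total steps: 7. Longest linear sequence: 7 steps (1 to 13).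

**Steps most likely to fail**

Step 6. The alkoxide may be drained faster by six-membered addition to C2 and opening of ring C to a ring-A phenoxide than it is consumed by substitution. If the way back from that resting state is too high, the closure stalls, or the phenoxide itself slowly attacks C2'. The fallback makes the same ether from the carbon side, by acid-promoted Markovnikov addition of a free 2'-phenol across the prenyl alkene (the hydroalkoxylation that turns ortho-prenylphenols into chromans). It sets out from ketone 5. Esterification (DCC, DMAP) with purchased 2,4-bis(benzyloxy)benzoic acid (OC(=O)c1ccc(OCc2ccccc2)cc1OCc1ccccc1) should give 3-benzyloxy-5-methoxy-2-(5-methylhex-4-enoyl)phenyl 2,4-bis(benzyloxy)benzoate F1. LiN(SiMe3)2 in THF then gives the 1,3-diketone F2, which in NaOAc/AcOH closes to 5-benzyloxy-2-[2,4-bis(benzyloxy)phenyl]-7-methoxy-3-(3-methylbut-2-enyl)chromen-4-one F3. BCl3 with pentamethylbenzene in CH2Cl2 at −78 °C removes the three benzyl groups without touching the alkene and should give 2-(2,4-dihydroxyphenyl)-5-hydroxy-7-methoxy-3-(3-methylbut-2-enyl)chromen-4-one F4. Catalytic p-TsOH in toluene at 60 °C then closes the oxocine, and the route is rejoined at the target 13.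

Step 4. Acyl transfer onto the branched enolate may be slow enough that the enolate oxygen or the amide base displaces the ortho fluoride before the diketone is formed. The fallback builds C2–C3 by aldol addition instead of acyl transfer, so no aryl ketone sits ortho to the fluoride while a base is present. It sets out from ketone 5. Double deprotonation with LiN(i-Pr)2 in THF at −78 °C gives the dilithium phenoxide–enolate F5, which is added to purchased 4-(benzyloxy)-2-fluorobenzaldehyde (O=Cc1ccc(OCc2ccccc2)cc1F) to give 1-(2-benzyloxy-6-hydroxy-4-methoxyphenyl)-2-[(4-benzyloxy-2-fluorophenyl)(hydroxy)methyl]-5-methylhex-4-en-1-one F6 as a mixture of diastereomers. Oxidation of the benzylic alcohol with Dess–Martin periodinane (NaHCO3, CH2Cl2) should give diketone 8, where the route is rejoined for the acetic acid stage of step 4.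

Step 2. Proton exchange between the mono-alkylated enolate and unreacted dianion may lead to double prenylation and returned ketone. The fallback moves the prenylation to the 1,3-diketone stage, where a stabilised enolate with a single remaining C–H is alkylated once. It sets out from ketone 2. Esterification with acid 6 (DCC, DMAP) should give 2-acetyl-3-benzyloxy-5-methoxyphenyl 4-benzyloxy-2-fluorobenzoate F7. Baker–Venkataraman rearrangement with LiN(SiMe3)2 in THF gives 1-(2-benzyloxy-6-hydroxy-4-methoxyphenyl)-3-(4-benzyloxy-2-fluorophenyl)propane-1,3-dione F8. C-Alkylation of F8 with prenyl bromide 3 (K2CO3, acetone, rt) should then give diketone 8, where the route is rejoined.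

**Further compounds**

F1 | step 6 | 3-benzyloxy-5-methoxy-2-(5-methylhex-4-enoyl)phenyl 2,4-bis(benzyloxy)benzoate | COc1cc(OC(=O)c2ccc(OCc3ccccc3)cc2OCc2ccccc2)c(C(=O)CCC=C(C)C)c(OCc2ccccc2)c1
F2 | step 6 | 1-(2-benzyloxy-6-hydroxy-4-methoxyphenyl)-3-[2,4-bis(benzyloxy)phenyl]-2-(3-methylbut-2-enyl)propane-1,3-dione (racemic, enolisable) | COc1cc(O)c(C(=O)C(CC=C(C)C)C(=O)c2ccc(OCc3ccccc3)cc2OCc2ccccc2)c(OCc2ccccc2)c1
F3 | step 6 | 5-benzyloxy-2-[2,4-bis(benzyloxy)phenyl]-7-methoxy-3-(3-methylbut-2-enyl)chromen-4-one | COc1cc(OCc2ccccc2)c2c(=O)c(CC=C(C)C)c(-c3ccc(OCc4ccccc4)cc3OCc3ccccc3)oc2c1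
F4 | step 6 | 2-(2,4-dihydroxyphenyl)-5-hydroxy-7-methoxy-3-(3-methylbut-2-enyl)chromen-4-one | COc1cc(O)c2c(=O)c(CC=C(C)C)c(-c3ccc(O)cc3O)oc2c1
F5 | step 4 | dilithium phenoxide–enolate of 5 (Z enolate expected) | [Li+].[Li+].COc1cc([O-])c(/C([O-])=C/CC=C(C)C)c(OCc2ccccc2)c1
F6 | step 4 | 1-(2-benzyloxy-6-hydroxy-4-methoxyphenyl)-2-[(4-benzyloxy-2-fluorophenyl)(hydroxy)methyl]-5-methylhex-4-en-1-one (mixture of diastereomers, racemic) | COc1cc(O)c(C(=O)C(CC=C(C)C)C(O)c2ccc(OCc3ccccc3)cc2F)c(OCc2ccccc2)c1
F7 | step 2 | 2-acetyl-3-benzyloxy-5-methoxyphenyl 4-benzyloxy-2-fluorobenzoate | COc1cc(OC(=O)c2ccc(OCc3ccccc3)cc2F)c(C(C)=O)c(OCc2ccccc2)c1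
F8 | step 2 | 1-(2-benzyloxy-6-hydroxy-4-methoxyphenyl)-3-(4-benzyloxy-2-fluorophenyl)propane-1,3-dione | COc1cc(O)c(C(=O)CC(=O)c2ccc(OCc3ccccc3)cc2F)c(OCc2ccccc2)c1
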